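**Conventions.** Compound numbers 1–17 are those of the steps below. Atoms are numbered on the target: five-ring C1(CH3)–C2–C3–C4(OH)(i-Pr)–C5(H), seven-ring C5–C6(OAr)–C7–C8(CH3)=C9–C10(=O)–C1. C11 is the carbon that becomes the methyl group on C1. "α" is the face of H5, "β" the face of the C1 methyl group.

## Analysis of the target

Target 17 is a daucane-type hydroazulene: a cyclopentane (C1–C5) fused along C1–C5 to a cycloheptenone (C5–C10, C1), with a 4-methoxybenzoate on C6, a vinylic methyl on C8 and the ketone on C10. It has four contiguous stereocentres, (1S,4R,5S,6S) in this numbering. The ring fusion is trans (C1 methyl β, H5 α), the C4 hydroxyl is β and its isopropyl α, and the C6 ester oxygen is α, so H5 and H6 are trans. The ester is a δ-acyloxy enone and can lose the carboxylate by vinylogous β-elimination under base. The tertiary C4 alcohol can dehydrate under strong acid. The difficulty is that a quaternary carbon (C1) and a fully substituted carbinol (C4) flank the ring-fusion CH (C5) in a trans-fused 5-7 system, with a further stereocentre (C6) on the other side of C5. The strategy rests on one mapping: C1, C6, C7, C8, C9 and C10, with the methyl on C8 and the oxygen on C10, are the six carbons of a 2-methoxy-4-methylphenyl ring (C1 ipso, C10 the methoxy-bearing ortho carbon, C8 para). The seventh ring carbon, C5, lies next to the C4 oxygen and can be the carbon of a ketocarbene tied to the arene through C2–C3–C4, so inserting C5 into the arene C1–C6 bond makes both rings at once.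

## Retrosynthetic reasoning

**Ester C–O bond (17 ⇒ 15 + 16).** The acyl–oxygen bond at C6 is cut first. The anisate is the only leaving group in the molecule that sits δ to the enone, so it is put on last. The forward reaction must acylate the secondary C6 hydroxyl of 15 with 16 and leave the tertiary C4 hydroxyl alone.

**C6–O bond and the C7 hydrogen (15 ⇒ 14 ⇒ 13 ⇒ 12).** Removing the C6 oxygen and one C7 hydrogen uncovers the cross-ring dienone 12. This works because C6 is the δ-carbon of that dienone and C8, the β-carbon, is blocked by its methyl group. Forward, a boron nucleophile adds at C6 (13), is oxidised to the alcohol (14), and the alkene is moved into conjugation (15). The step has to put the oxygen on the α face, which is the face away from the angular methyl.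

**C1–C11 bond (12 ⇒ 11 ⇒ 10).** The angular methyl is cut off as one carbon. The C10 ketone then becomes the methyl enol ether C1=C10 of 10, with cyclopropane 11 as the carrier of the extra carbon. Cutting here lets the C4 hydroxyl, which is on the β face, deliver the carbon to that same face. An enolate alkylation at C1 would not do this: it would be expected to place the methyl trans to the neighbouring C5–C6 bond and give the cis ring fusion.

**C4–isopropyl bond (10 ⇒ 9).** The tertiary carbinol is cut to the cyclopentanone 9. The forward addition has to beat enolisation toward C5 and has to come from the face of H5.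

**C5–C1 and C5–C6 bonds (9 ⇒ 8 ⇒ 7).** Both bonds to C5 inside the rings are cut, which returns the seven-ring to a benzene ring and the five-ring to an open chain ending in a diazoketone. This is the only cut that removes both rings in one step and leaves an arene that already holds the C8 methyl and the C10 oxygen. Forward, the carbene carbon must add across C1–C6 (not C1–C10) and with one absolute sense at C5.

**C4–C5 bond (7 ⇒ 6 + 5 ⇒ 4).** The diazoketone is cut between the carbonyl and the diazo carbon to the acid 4 (activated as 6) and the one-carbon diazo reagent 5.

**C2–C3 bond (4 ⇒ 3 ⇒ 1 + 2).** The propanoic acid chain is cut next to the benzylic carbon through the cinnamic acid 3 to aldehyde 1 and the two-carbon donor 2. Both are cheap and the arene substitution pattern is bought, not made.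

## Alternatives that were turned down

Alternative 1: The seven-ring is cut at C7–C8 and C1–C10 into a four-carbon and a three-carbon piece. The four-carbon piece is the 2-silyloxydiene A2, whose C5=C1 alkene lies in a ready-made cyclopentene carrying C4. The three-carbon piece is the siloxy-substituted vinyldiazoacetate A3. Forward, a chiral dirhodium carboxylate forms the vinylcarbenoid, which cyclopropanates the terminal C6=C7 bond; Cope rearrangement of the cis-divinylcyclopropane then gives A1. In its favour: it is convergent, C4 can come from the chiral pool, and donor/acceptor carbenoids are the most dependable class for asymmetric cyclopropanation. On enantiocontrol it is stronger than the chosen plan, whose carbenoid is of the less selective acceptor-only type. Against it: the Cope step must form the quaternary C1 at a tetrasubstituted alkene terminus next to the fully substituted C4, with unknown matching between catalyst and substrate. A1 is also at the wrong oxidation level in three places. C8 carries an ester that must be taken down to a methyl group, C10 is an alcohol, and C5 and C6 are locked in a tetrasubstituted silyl enol ether. H5 and the C6 carbinol, two of the four stereocentres, would therefore still have to be set by protonation and ketone reduction, with no clear bias to the trans fusion. About eight steps would follow its key step against six here. What the chosen strategy offers in place of the better enantiocontrol is that the C8 methyl, the C10 oxygen and H5 all come out of the key step in their final form.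

Alternative 2: The five-ring is closed last by cutting C3–C4. Forward, a samarium-mediated Barbier reaction converts the primary iodide of cycloheptanone A5 into an organometallic that adds to the isopropyl ketone and gives A4. In its favour: such closures onto hindered ketones are robust, no asymmetric catalysis is needed at that point, and the trans relation of the C1 and C5 substituents is fixed before the ring closes. Its key step is safer than the Buchner step. Against it: A5 already holds three contiguous stereocentres including the quaternary C1, so the hard problem is only moved to an unsolved precursor. The C10 ketone competes for the electron-transfer reagent. The face of the acyclic C4 ketone that is attacked depends on rotamer preferences. A4 has neither the C8 methyl nor the C8=C9 alkene, so enone formation, methyl conjugate addition and a second dehydrogenation would follow. The chosen strategy offers, in place of the safer key step, a far shorter route in which both rings come from a flat arene in one step.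

Alternative 3: The C1–C5 bond is traced back to a C1–C6 bond of a decalin. Forward, an alkoxide base deprotonates the tertiary C6 hydroxyl of the diol monomesylate A7. C1 then shifts from C6 to C5 anti to the leaving group, C6 becomes a ketone, and the two six-rings become the five- and seven-rings of A6. In its favour: the shift is stereospecific (retention at C1, inversion at C5), well understood, and decalins with the angular methyl can be had in enantiopure form by annulation chemistry. On certainty of absolute and relative configuration it is stronger than the chosen plan. Against it: A7 needs three neighbouring oxygenated carbons (C4, C5, C6) in a defined all-cis arrangement, with the isopropyl carbinol next to the diol. A6 has its ketone on C6, so the C6 alcohol must be made by reduction next to an epimerisable C5. A6 also lacks the C8 methyl and the C8=C9 alkene, which would have to be built from C10 after deketalisation in the presence of the C6 oxygen. The route would be well over fifteen steps. The chosen strategy gives up some per-step certainty and offers a ten-step sequence with the C8/C10 pattern present from the start.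

Key step: step 4

**Assumption (remark on the chemistry):** Rh2(S-PTTL)4 is taken to give the (8aR) enantiomer of 9. If the sense of induction proves opposite, the mirror-image catalyst Rh2(R-PTTL)4 is used and nothing else changes.

## Route

Step 1
Reactants: 1 2-methoxy-4-methylbenzaldehyde; 2 malonic acid
Product: 3 (E)-3-(2-methoxy-4-methylphenyl)prop-2-enoic acid
Conditions: pyridine, piperidine (cat.), 100 °C
Reagents that add atoms: none
Why: Knoevenagel–Doebner condensation; amine-catalysed condensation with malonic acid is followed by decarboxylation in hot pyridine and should give the E cinnamic acid, as is usual for ortho-alkoxybenzaldehydes.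

Step 2
Reactants: 3 (E)-3-(2-methoxy-4-methylphenyl)prop-2-enoic acid
Product: 4 3-(2-methoxy-4-methylphenyl)propanoic acid
Conditions: H2 (1 atm), Pd/C (10%), EtOAc, rt
Reagents that add atoms: none
Why: Heterogeneous catalytic hydrogenation of a cinnamic acid double bond; the arene, the aryl ether and the acid are inert under these conditions.

Step 3
Reactants: 4 3-(2-methoxy-4-methylphenyl)propanoic acid; 5 (trimethylsilyl)diazomethane
Product: 7 1-diazo-4-(2-methoxy-4-methylphenyl)butan-2-one, via acid chloride 6 (not isolated)
Conditions: (COCl)2, DMF (cat.), CH2Cl2, 0 °C to rt; evaporate; then 5 (2 equiv), MeCN–THF, 0 °C to rt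
Reagents that add atoms: oxalyl chloride, O=C(Cl)C(Cl)=O (chlorine of 6 only; none remains in 7)
Why: Acid chloride formation followed by acylation of the silylated diazomethane (Arndt–Eistert-type diazoketone synthesis); the silyl group of the first-formed α-silyl diazoketone is removed by the chloride released. No Lewis acid is present that could close the chain onto the electron-rich ring.

Step 4
Reactants: 7 1-diazo-4-(2-methoxy-4-methylphenyl)butan-2-one
Product: 9 (8aR)-4-methoxy-6-methyl-3,8a-dihydroazulen-1(2H)-one, via norcaradiene 8 (not isolated)
Conditions: Rh2(S-PTTL)4 (dirhodium tetrakis[N-phthaloyl-(S)-tert-leucinate], 1 mol %), CH2Cl2, slow addition of 7, 0 °C to rt; filtration through neutral alumina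
Reagents that add atoms: none
Why: This is an intramolecular Buchner reaction: the dirhodium carboxylate takes the diazo nitrogen from 7, and the electrophilic rhodium ketocarbenoid at C5 cyclopropanates the C1–C6 bond of the arene to give norcaradiene 8, which opens by thermal disrotatory six-electron electrocyclisation to cycloheptatriene 9. The closest known reaction type is the rhodium- or copper-catalysed cyclisation of 1-diazo-4-arylbutan-2-ones to 3,8a-dihydroazulen-1(2H)-ones, for which enantioselective versions with chiral catalysts exist; the ortho-methoxy, para-methyl arene is a new substrate, not a new reaction. The five-ring closes by 5-exo attack of the carbenoid carbon on the ipso carbon C1 through the tether C2–C3–C4, and the seven-ring is made from the benzene ring by one-carbon enlargement when the C1–C6 bond of 8 breaks. C5 is the only stereocentre of 9 (C1 and C6 of 8 become sp2 again); it is set in the cyclopropanation by the chiral pocket of the four N-phthaloyl-tert-leucinate ligands, which decides the enantiotopic face of the carbenoid that meets the arene, and the ring opening does not touch it. The step needs addition across C1–C6 and not across C1–C10: C10 carries the methoxy group, so bonding there would create a fully substituted, crowded cyclopropane carbon, whereas C6 is an unhindered CH. It also needs cyclopropanation to win over aromatic substitution to a 2-tetralone, which is why a carboxylate catalyst of moderate electrophilicity, slow addition and strictly acid-free handling are used. Because the C4 carbonyl is a π-acceptor on C5, 9 should stay in mobile equilibrium with 8; both hold the same C5 configuration, and the material is taken into step 5 without delay because enolisation toward C5 would erase it.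

Step 5
Reactants: 9 (8aR)-4-methoxy-6-methyl-3,8a-dihydroazulen-1(2H)-one
Product: 10 (1R,8aR)-4-methoxy-6-methyl-1-(propan-2-yl)-1,2,3,8a-tetrahydroazulen-1-ol
Conditions: i-PrMgCl, CeCl3 (anhydrous), THF, −78 °C; pH 7 buffer work-up
Reagents that add atoms: isopropylmagnesium chloride, CC(C)[Mg]Cl
Why: 1,2-Addition of an organocerium reagent, whose low basicity suppresses enolisation at the acidic C5–H and β-hydride reduction. The isopropyl group should enter the cyclopentanone face that carries H5, anti to the C5–C6 bond that projects over the other face, so the hydroxyl ends up β (4R); tautomer 8 would be attacked in the same sense and its adduct opens to the same triene.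

Step 6
Reactants: 10 (1R,8aR)-4-methoxy-6-methyl-1-(propan-2-yl)-1,2,3,8a-tetrahydroazulen-1-ol
Product: 11 (1R,3R,8R,9R)-3-methoxy-5-methyl-9-(propan-2-yl)tricyclo[6.3.0.0^{1,3}]undeca-4,6-dien-9-ol (cyclopropane C1–C11–C10, C11 on the β face)
Conditions: Et2Zn (3 equiv), CH2I2 (3 equiv), CH2Cl2, −10 to 0 °C; pyridine, then aq. NaHCO3
Reagents that add atoms: diiodomethane, ICI
Why: Hydroxyl-directed Simmons–Smith cyclopropanation (Furukawa variant): the zinc alkoxide of the C4 hydroxyl binds the carbenoid and delivers CH2 to the β face of the C1=C10 enol ether, so C11 is set cis to the hydroxyl and trans to H5, against the purely steric preference. Site selectivity rests on the enol ether being the most electron-rich alkene and on geometry: the cyclopentane plane is the nodal plane of C1=C10, so the C4 oxygen sits directly over one π face, whereas it lies close to the nodal plane of C6=C7.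

Step 7
Reactants: 11 (1R,3R,8R,9R)-3-methoxy-5-methyl-9-(propan-2-yl)tricyclo[6.3.0.0^{1,3}]undeca-4,6-dien-9-ol
Product: 12 (1R,3aS,8aR)-1-hydroxy-3a,6-dimethyl-1-(propan-2-yl)-2,3,3a,8a-tetrahydroazulen-4(1H)-one
Conditions: HCl (0.5 M aq), THF, 0 °C to rt
Reagents that add atoms: water, O (the C10 carbonyl oxygen)
Why: Acid-mediated opening of an alkoxycyclopropane to an α-methyl ketone: protonation at the unsubstituted carbon C11 with cleavage of C10–C11 is helped by the methoxy group and by the dienyl substituent on C10, and the conjugated oxocarbenium ion is hydrolysed to the C10 ketone. No bond to C1 is broken, so the new methyl group keeps the configuration set in step 6 (1S in target numbering).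

Step 8
Reactants: 12 (1R,3aS,8aR)-1-hydroxy-3a,6-dimethyl-1-(propan-2-yl)-2,3,3a,8a-tetrahydroazulen-4(1H)-one
Product: 14 (1R,3aS,8S,8aS)-1,8-dihydroxy-3a,6-dimethyl-1-(propan-2-yl)-2,3,3a,5,8,8a-hexahydroazulen-4(1H)-one, via allylboronate 13 (not isolated)
Conditions: CuCl (5 mol %), NaOt-Bu (10 mol %), DPEphos (5 mol %), B2pin2, MeOH, THF, rt; then NaBO3·4H2O, THF–H2O, rt
Reagents that add atoms: bis(pinacolato)diboron, CC1(C)OB(OC1(C)C)B2OC(C)(C)C(C)(C)O2 (boryl group of 13); sodium perborate, [Na+].[O-]OB=O (the C6 oxygen of 14)
Why: Copper-catalysed conjugate boration of an α,β,γ,δ-unsaturated ketone at the δ-carbon, then oxidation of the C–B bond with retention: the β-carbon C8 is fully substituted, so the boryl–copper species adds at C6, and protonation of the copper dienolate at C9 gives 13. The bulky reagent should approach C6 from the α face, anti to the angular C1 methyl that stands 1,3-syn-axial over the β face, which sets 6S.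

Step 9
Reactants: 14 (1R,3aS,8S,8aS)-1,8-dihydroxy-3a,6-dimethyl-1-(propan-2-yl)-2,3,3a,5,8,8a-hexahydroazulen-4(1H)-one
Product: 15 (1R,3aS,8S,8aS)-1,8-dihydroxy-3a,6-dimethyl-1-(propan-2-yl)-2,3,3a,7,8,8a-hexahydroazulen-4(1H)-one
Conditions: DBU (0.2 equiv), CH2Cl2, rt
Reagents that add atoms: none
Why: Base-mediated equilibration of a β,γ- to an α,β-unsaturated ketone through the dienolate (deprotonation at C9, reprotonation at C7); the conjugated trisubstituted enone is the more stable isomer, and any material already protonated at C7 in step 8 is this same compound. A catalytic amidine base at room temperature is chosen so that the δ-hydroxyl is not expelled; C6 is not involved.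

Step 10
Reactants: 15 (1R,3aS,8S,8aS)-1,8-dihydroxy-3a,6-dimethyl-1-(propan-2-yl)-2,3,3a,7,8,8a-hexahydroazulen-4(1H)-one; 16 4-methoxybenzoyl chloride
Product: 17 (3R,3aS,4S,8aS)-3-hydroxy-6,8a-dimethyl-8-oxo-3-(propan-2-yl)-1,2,3,3a,4,5,8,8a-octahydroazulen-4-yl 4-methoxybenzoate
Conditions: Et3N, DMAP (0.1 equiv), CH2Cl2, 0 °C
Reagents that add atoms: none
Why: Nucleophile-catalysed acylation (DMAP): only the secondary C6 hydroxyl should react, the tertiary C4 hydroxyl being too hindered. Low temperature and a short reaction time are used because the product is a δ-acyloxy enone that could lose the carboxylate by vinylogous β-elimination on long exposure to base.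

## Compound list

1 | 2-methoxy-4-methylbenzaldehyde | COc1cc(C)ccc1C=O | starting material
2 | malonic acid | OC(=O)CC(=O)O | starting material
3 | (E)-3-(2-methoxy-4-methylphenyl)prop-2-enoic acid | COc1cc(C)ccc1/C=C/C(=O)O | intermediate
4 | 3-(2-methoxy-4-methylphenyl)propanoic acid | COc1cc(C)ccc1CCC(=O)O | intermediate
5 | (trimethylsilyl)diazomethane | C[Si](C)(C)C=[N+]=[N-] | starting material
6 | 3-(2-methoxy-4-methylphenyl)propanoyl chloride | COc1cc(C)ccc1CCC(Cl)=O | intermediate (not isolated)
7 | 1-diazo-4-(2-methoxy-4-methylphenyl)butan-2-one | COc1cc(C)ccc1CCC(=O)C=[N+]=[N-] | intermediate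
8 | (1R,5R,6R)-10-methoxy-8-methyltricyclo[4.4.0.0^{1,5}]deca-7,9-dien-4-one (norcaradiene valence isomer of 9) | O=C1CC[C@@]23C(OC)=CC(C)=C[C@@H]2[C@@H]13 | intermediate (not isolated)
9 | (8aR)-4-methoxy-6-methyl-3,8a-dihydroazulen-1(2H)-one | O=C1CCC2=C(OC)C=C(C)C=C[C@@H]12 | intermediate
10 | (1R,8aR)-4-methoxy-6-methyl-1-(propan-2-yl)-1,2,3,8a-tetrahydroazulen-1-ol | COC1=C2CC[C@@](O)(C(C)C)[C@@H]2C=CC(C)=C1 | intermediate
11 | (1R,3R,8R,9R)-3-methoxy-5-methyl-9-(propan-2-yl)tricyclo[6.3.0.0^{1,3}]undeca-4,6-dien-9-ol | CO[C@@]12C[C@@]13CC[C@@](O)(C(C)C)[C@@H]3C=CC(C)=C2 | intermediate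
12 | (1R,3aS,8aR)-1-hydroxy-3a,6-dimethyl-1-(propan-2-yl)-2,3,3a,8a-tetrahydroazulen-4(1H)-one | C1=CC(C)=CC(=O)[C@@]2(C)CC[C@@](O)(C(C)C)[C@H]12 | intermediate
13 | (1R,3aS,8S,8aR)-1-hydroxy-3a,6-dimethyl-1-(propan-2-yl)-8-(4,4,5,5-tetramethyl-1,3,2-dioxaborolan-2-yl)-2,3,3a,5,8,8a-hexahydroazulen-4(1H)-one | CC1(C)OB(OC1(C)C)[C@H]2C=C(C)CC(=O)[C@@]3(C)CC[C@@](O)(C(C)C)[C@H]23 | intermediate (not isolated)
14 | (1R,3aS,8S,8aS)-1,8-dihydroxy-3a,6-dimethyl-1-(propan-2-yl)-2,3,3a,5,8,8a-hexahydroazulen-4(1H)-one | O[C@H]1C=C(C)CC(=O)[C@@]2(C)CC[C@@](O)(C(C)C)[C@H]12 | intermediate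
15 | (1R,3aS,8S,8aS)-1,8-dihydroxy-3a,6-dimethyl-1-(propan-2-yl)-2,3,3a,7,8,8a-hexahydroazulen-4(1H)-one | O[C@H]1CC(C)=CC(=O)[C@@]2(C)CC[C@@](O)(C(C)C)[C@H]12 | intermediate
16 | 4-methoxybenzoyl chloride | COc1ccc(cc1)C(Cl)=O | starting material
17 | (3R,3aS,4S,8aS)-3-hydroxy-6,8a-dimethyl-8-oxo-3-(propan-2-yl)-1,2,3,3a,4,5,8,8a-octahydroazulen-4-yl 4-methoxybenzoate | COc1ccc(C(=O)O[C@H]2CC(C)=CC(=O)[C@@]3(C)CC[C@@](O)(C(C)C)[C@H]23)cc1 | target

## Step count and least certain steps

Total step count: 10. Longest linear sequence: 10 steps (1 to 17); the route is linear, with 2, 5 and 16 entering as purchased reagents.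

**Step 4 (key step).** The most likely failure is incomplete control of C5. An acceptor-only carbenoid on this untested arene may give only modest enantiofacial discrimination, and the C5 hydrogen of 9 (α to the ketone and doubly allylic) can be lost through the enol. Addition toward the methoxy-bearing side and aromatic substitution are lesser concerns. The fallback separates ring construction from enantiocontrol. It sets out from 7: cyclisation with achiral Rh2(OAc)4 in CH2Cl2 should give racemic 4-methoxy-6-methyl-3,8a-dihydroazulen-1(2H)-one F1. A kinetic resolution by Corey–Bakshi–Shibata reduction follows, with (S)-2-methyl-CBS-oxazaborolidine and about 0.55 equiv of BH3·SMe2 in THF at −40 °C. For the (8aS) ketone the hydride delivery preferred by the catalyst coincides with the substrate's own preference (the face of H5), so this enantiomer should be reduced faster, to (1R,8aS)-4-methoxy-6-methyl-1,2,3,8a-tetrahydroazulen-1-ol F2. The (8aR) ketone is the mismatched case and should be left behind; after separation it is 9, where the fallback rejoins the route.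

**Step 7.** The most likely failure is protonation of the diene in place of the cyclopropane CH2. That would give a cyclopropylcarbinyl cation next to the oxygenated carbon, open to ring enlargement or skeletal rearrangement, and stronger acid would also endanger the tertiary C4 carbinol. The fallback replaces the cationic opening by a fluoride-triggered one. It sets out from 10: mild hydrolysis of the enol ether (oxalic acid, wet THF) should give (1R,8aR)-1-hydroxy-6-methyl-1-(propan-2-yl)-2,3,3a,8a-tetrahydroazulen-4(1H)-one F3 as a mixture of C1 epimers. Kinetic deprotonation at C1 with LiN(i-Pr)2 (2.2 equiv) and trapping with t-BuMe2SiCl/HMPA should silylate the enolate oxygen but not the hindered tertiary alkoxide. This gives (1R,8aR)-4-[tert-butyl(dimethyl)silyloxy]-6-methyl-1-(propan-2-yl)-1,2,3,8a-tetrahydroazulen-1-ol F4. The hydroxyl-directed Simmons–Smith reaction of step 6 then gives (1R,3R,8R,9R)-3-[tert-butyl(dimethyl)silyloxy]-5-methyl-9-(propan-2-yl)tricyclo[6.3.0.0^{1,3}]undeca-4,6-dien-9-ol F5. Bu4NF in wet THF frees the cyclopropanolate, which opens toward the less substituted carbon C11 and is protonated there, returning to the route at 12.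

**Step 8.** The most likely failure is poor facial selectivity at C6, since both faces carry a substituent 1,3 to C6. Loss of the C5 configuration by vinylogous enolisation under the alkoxide co-catalyst is a second risk. The fallback delivers oxygen as an electrophile under neutral conditions and sets out from 12. Dimethyldioxirane in acetone at 0 °C should epoxidise the electron-richer distal alkene C6=C7 from the α face, giving the 6α,7α-epoxide of 12, F6. Pd(PPh3)4 (zerovalent palladium) with HCO2H and Et3N in THF should then ionise the allylic C7–O bond and deliver hydride to C7, leaving the C6 alcohol and the conjugated enone. This returns to the route at 15, so step 9 is not needed on this path.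

**Step 9.** The most likely failure is loss of the δ-hydroxyl from the dienolate by vinylogous β-elimination, which would lead back to 12, or incomplete equilibration. The fallback changes the order so that the isomerisation is run while C6 still carries boron, which is not a leaving group. It sets out from 13, isolated by leaving out the perborate in step 8. DBU in CH2Cl2 should move the alkene into conjugation to give (1R,3aS,8S,8aR)-1-hydroxy-3a,6-dimethyl-1-(propan-2-yl)-8-(4,4,5,5-tetramethyl-1,3,2-dioxaborolan-2-yl)-2,3,3a,7,8,8a-hexahydroazulen-4(1H)-one F7. Oxidation with NaBO3·4H2O then returns to the route at 15.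

## Further compounds

F1 | step 4 | racemic 4-methoxy-6-methyl-3,8a-dihydroazulen-1(2H)-one | O=C1CCC2=C(OC)C=C(C)C=CC12
F2 | step 4 | (1R,8aS)-4-methoxy-6-methyl-1,2,3,8a-tetrahydroazulen-1-ol | COC1=C2CC[C@@H](O)[C@H]2C=CC(C)=C1
F3 | step 7 | (1R,8aR)-1-hydroxy-6-methyl-1-(propan-2-yl)-2,3,3a,8a-tetrahydroazulen-4(1H)-one, mixture of epimers at C3a (target C1) | C1=CC(C)=CC(=O)C2CC[C@@](O)(C(C)C)[C@H]12
F4 | step 7 | (1R,8aR)-4-[tert-butyl(dimethyl)silyloxy]-6-methyl-1-(propan-2-yl)-1,2,3,8a-tetrahydroazulen-1-ol | CC(C)(C)[Si](C)(C)OC1=C2CC[C@@](O)(C(C)C)[C@@H]2C=CC(C)=C1
F5 | step 7 | (1R,3R,8R,9R)-3-[tert-butyl(dimethyl)silyloxy]-5-methyl-9-(propan-2-yl)tricyclo[6.3.0.0^{1,3}]undeca-4,6-dien-9-ol | CC(C)(C)[Si](C)(C)O[C@@]12C[C@@]13CC[C@@](O)(C(C)C)[C@@H]3C=CC(C)=C2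
F6 | step 8 | 6α,7α-epoxide of 12 (oxirane across C6–C7 on the face of H5; C8=C9 enone, C4 carbinol and C1 methyl unchanged) | CC1=CC(=O)[C@@]2(C)CC[C@@](O)(C(C)C)[C@@H]2[C@H]3O[C@@H]13
F7 | step 9 | (1R,3aS,8S,8aR)-1-hydroxy-3a,6-dimethyl-1-(propan-2-yl)-8-(4,4,5,5-tetramethyl-1,3,2-dioxaborolan-2-yl)-2,3,3a,7,8,8a-hexahydroazulen-4(1H)-one | CC1(C)OB(OC1(C)C)[C@H]2CC(C)=CC(=O)[C@@]3(C)CC[C@@](O)(C(C)C)[C@H]23
A1 | alternative 1 | methyl 4-[tert-butyl(dimethyl)silyloxy]-3a-methyl-1-(propan-2-yl)-1,8-bis(triethylsilyloxy)-1,2,3,3a,4,7-hexahydroazulene-6-carboxylate (configuration as in the SMILES) | COC(=O)C1=C[C@@H](O[Si](C)(C)C(C)(C)C)[C@@]2(C)CC[C@@](O[Si](CC)(CC)CC)(C(C)C)C2=C(O[Si](CC)(CC)CC)C1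
A2 | alternative 1 | triethyl{[(1R)-3-methyl-1-(propan-2-yl)-2-(1-triethylsilyloxyethenyl)cyclopent-2-en-1-yl]oxy}silane | C=C(O[Si](CC)(CC)CC)C1=C(C)CC[C@@]1(O[Si](CC)(CC)CC)C(C)C
A3 | alternative 1 | methyl (E)-4-[tert-butyl(dimethyl)silyloxy]-2-diazobut-3-enoate | COC(=O)C(=[N+]=[N-])/C=C/O[Si](C)(C)C(C)(C)C
A4 | alternative 2 | (1R,3aS,8S,8aS)-8-[tert-butyl(dimethyl)silyloxy]-1-hydroxy-3a-methyl-1-(propan-2-yl)octahydroazulen-4(1H)-one | CC(C)(C)[Si](C)(C)O[C@H]1CCCC(=O)[C@@]2(C)CC[C@@](O)(C(C)C)[C@H]12
A5 | alternative 2 | (2S,3S,4S)-4-[tert-butyl(dimethyl)silyloxy]-2-(2-iodoethyl)-2-methyl-3-(2-methylpropanoyl)cycloheptan-1-one | CC(C)(C)[Si](C)(C)O[C@H]1CCCC(=O)[C@@](C)(CCI)[C@@H]1C(=O)C(C)C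
A6 | alternative 3 | trans-fused hydroazulen-6-one with C4 hydroxyl and isopropyl, C1 methyl and C10 ethylene ketal (target numbering; configuration as in the SMILES) | O=C1CCCC2(OCCO2)[C@@]3(C)CC[C@@](O)(C(C)C)[C@H]13
A7 | alternative 3 | cis-fused decalin diol monomesylate: C1 methyl, C6 hydroxyl, C5 mesylate and C4 hydroxyl all on one face, C4 isopropyl, C10 ethylene ketal (target numbering; C1 bonded to C6) | O[C@]12CCCC3(OCCO3)[C@@]1(C)CC[C@@](O)(C(C)C)[C@@H]2OS(C)(=O)=O
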